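## Retrosynthetic overview

1. The free phenol is unmasked last, by hydrogenolysis of a benzyl ether.
2. Key C–C disconnection: the aryl–CH2 bond, made by copper-catalysed opening of (S)-2-tridecyloxirane at its CH2 end with a 3-(benzyloxy)-5-methoxyphenyl Grignard reagent (from 3-bromo-5-methoxyphenol).
3. The (S)-epoxide comes from (S)-1-chloropentadecan-2-ol, made by ketoreductase reduction of achiral 1-chloropentadecan-2-one; this sets the only stereocentre.
4. The chloroketone comes from tridecylmagnesium bromide and 2-chloro-N-methoxy-N-methylacetamide (C2–C3 bond).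
5. Rings: the benzene ring is bought intact; the only ring formed is the oxirane (after the enzymatic step), and it is opened again in the coupling.

Assumption: the ketoreductase is picked from a commercial screening panel as the variant that gives the (S)-chlorohydrin in at least 99% ee; the building blocks are catalogue chemicals.

## Route

Step 1
Reactants: 1 1-bromotridecane; 2 2-chloro-N-methoxy-N-methylacetamide
Product: 4 1-chloropentadecan-2-one, via tridecylmagnesium bromide 3 (not isolated)
Conditions: 1, Mg turnings, iodine (cat.), THF, 45 °C; then added to 2, THF, −20 → 0 °C; sat. aq. NH4Cl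
Reagents that add atoms: none
Why: Weinreb ketone synthesis; the N-methoxy-N-methylamide takes up exactly one equivalent of the Grignard reagent and releases the ketone only on aqueous quench, so the chloromethyl ketone forms without over-addition.

Step 2
Reactants: 4 1-chloropentadecan-2-one
Product: 5 (S)-1-chloropentadecan-2-ol
Conditions: ketoreductase (NADPH-dependent alcohol dehydrogenase, (S)-selective), NADP+ (cat.), iPrOH / K2HPO4–KH2PO4 buffer pH 7.0 (3:7), MgSO4 (2 mM), 30 °C, 24 h
Reagents that add atoms: none
Why: Biocatalytic asymmetric ketone reduction by a ketoreductase (hydride from NADPH, recycled by isopropanol); the enzyme places the small CH2Cl group and the long alkyl chain in different pockets and delivers hydride to one carbonyl face only (anti-Prelog sense), which creates the (S)-carbinol centre.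

Step 3
Reactants: 5 (S)-1-chloropentadecan-2-ol
Product: 6 (S)-2-tridecyloxirane
Conditions: NaOH (2 M aq., 1.5 equiv), EtOH, 0 °C → rt, 1 h
Reagents that add atoms: none
Why: Intramolecular Williamson etherification (SN2 of the alkoxide on the primary C–Cl); the carbinol carbon is not attacked, so the (S)-configuration passes unchanged into the oxirane.

Step 4
Reactants: 7 3-bromo-5-methoxyphenol
Product: 8 1-(benzyloxy)-3-bromo-5-methoxybenzene
Conditions: BnBr (1.1 equiv), K2CO3, DMF, rt
Reagents that add atoms: benzyl bromide, BrCc1ccccc1
Why: Williamson ether synthesis on the phenoxide; the benzyl group masks the acidic OH so that the aryl Grignard reagent can be made, and it comes off cleanly by hydrogenolysis at the end.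

Step 5
Reactants: 8 1-(benzyloxy)-3-bromo-5-methoxybenzene (1.5 equiv); 6 (S)-2-tridecyloxirane
Product: 10 (S)-1-[3-(benzyloxy)-5-methoxyphenyl]pentadecan-2-ol, via arylmagnesium bromide 9 (not isolated)
Conditions: 8, Mg turnings, iodine (cat.), THF, reflux; then CuBr·SMe2 (10 mol%), 6, THF, −30 → 0 °C; sat. aq. NH4Cl
Reagents that add atoms: none
Why: Copper-catalysed Grignard opening of a terminal epoxide (SN2 at the unhindered CH2 carbon through an arylcuprate); the aryl–CH2 bond forms regioselectively and the stereocentre, which is not the site of attack, stays (S).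

Step 6
Reactants: 10 (S)-1-[3-(benzyloxy)-5-methoxyphenyl]pentadecan-2-ol
Product: 11 3-[(2S)-2-hydroxypentadecyl]-5-methoxyphenol
Conditions: H2 (1 atm), Pd/C (10 wt% Pd on carbon), EtOAc/EtOH, rt
Reagents that add atoms: none
Why: Hydrogenolysis of the aryl benzyl ether over palladium; the homobenzylic (not benzylic) secondary alcohol and the aryl methyl ether are inert, and no stereocentre is touched.

## Compound list

1 | 1-bromotridecane | CCCCCCCCCCCCCBr | starting material
2 | 2-chloro-N-methoxy-N-methylacetamide | CON(C)C(=O)CCl | starting material
3 | tridecylmagnesium bromide (formed in situ) | CCCCCCCCCCCCC[Mg]Br | intermediate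
4 | 1-chloropentadecan-2-one (achiral) | CCCCCCCCCCCCCC(=O)CCl | intermediate
5 | (S)-1-chloropentadecan-2-ol | CCCCCCCCCCCCC[C@H](O)CCl | intermediate
6 | (S)-2-tridecyloxirane | CCCCCCCCCCCCC[C@H]1CO1 | intermediate
7 | 3-bromo-5-methoxyphenol | COc1cc(O)cc(Br)c1 | starting material
8 | 1-(benzyloxy)-3-bromo-5-methoxybenzene | COc1cc(Br)cc(OCc2ccccc2)c1 | intermediate
9 | [3-(benzyloxy)-5-methoxyphenyl]magnesium bromide (formed in situ) | COc1cc([Mg]Br)cc(OCc2ccccc2)c1 | intermediate
10 | (S)-1-[3-(benzyloxy)-5-methoxyphenyl]pentadecan-2-ol | CCCCCCCCCCCCC[C@H](O)Cc1cc(OC)cc(OCc2ccccc2)c1 | intermediate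
11 | 3-[(2S)-2-hydroxypentadecyl]-5-methoxyphenol | CCCCCCCCCCCCC[C@H](O)Cc1cc(O)cc(OC)c1 | target

## Step count and risks

Total steps: 6. Longest linear sequence: 5 steps (steps 1, 2, 3, 5, 6 from 1-bromotridecane); the aryl branch is 3 steps (4, 5, 6).

**Step 2 (enzymatic reduction).** The very lipophilic chloroketone may be poorly accepted or poorly dispersed, or no panel enzyme may reach high ee. The fallback sets out from compound 4 and comes back at compound 6, replacing enzymatic reduction by a chemocatalytic kinetic resolution at the epoxide stage. Ketone 4 is reduced without selectivity (NaBH4, MeOH, 0 °C) to racemic 1-chloropentadecan-2-ol F1. This is closed with NaOH in EtOH to racemic 2-tridecyloxirane F2. F2 is then submitted to hydrolytic kinetic resolution with (S,S)-(salen)Co(OAc) (0.5 mol%, a trivalent cobalt complex; salen = N,N'-bis(3,5-di-tert-butylsalicylidene)cyclohexane-1,2-diamine dianion) and H2O (0.55 equiv), 0 °C → rt. The (R)-epoxide is hydrolysed to (R)-pentadecane-1,2-diol F3, which is removed by chromatography, and the unreacted (S)-epoxide 6 is recovered in at least 99% ee (maximum 50% yield).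

**Step 5 (aryl Grignard formation and epoxide opening).** The Grignard reagent may be slow to form, and magnesium halide can open the epoxide to a bromohydrin. The fallback sets out from compound 8 (with epoxide 6 as partner) and comes back at compound 10, avoiding magnesium and copper altogether. Bromide 8 undergoes halogen–lithium exchange (n-BuLi, THF, −78 °C) to [3-(benzyloxy)-5-methoxyphenyl]lithium F4. Epoxide 6 and then BF3·OEt2 are added at −78 °C, so that the Lewis-acid-activated oxirane is opened at the CH2 terminus by the aryllithium. Aqueous work-up gives 10 with the stereocentre untouched.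

**Step 1 (Grignard addition to the chloro Weinreb amide).** Enolisation of the acidic ClCH2 group, chloride displacement or double addition can lower the yield. The fallback sets out from compound 3 and comes back at compound 4, introducing the chlorine only after the C–C bond is made. Grignard reagent 3 is added to N-methoxy-N-methylacetamide (THF, 0 °C) to give pentadecan-2-one F5. Kinetic deprotonation at the methyl group (LiN(iPr)2, THF, −78 °C) and trapping with Me3SiCl gives trimethyl(pentadec-1-en-2-yloxy)silane F6. Chlorination of this enol silane with N-chlorosuccinimide (THF, 0 °C) gives chloroketone 4 regioselectively.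

## Further compounds

F1 | step 2 | racemic 1-chloropentadecan-2-ol | CCCCCCCCCCCCCC(O)CCl
F2 | step 2 | racemic 2-tridecyloxirane | CCCCCCCCCCCCCC1CO1
F3 | step 2 | (R)-pentadecane-1,2-diol | CCCCCCCCCCCCC[C@@H](O)CO
F4 | step 5 | [3-(benzyloxy)-5-methoxyphenyl]lithium | [Li]c1cc(OC)cc(OCc2ccccc2)c1
F5 | step 1 | pentadecan-2-one | CCCCCCCCCCCCCC(C)=O
F6 | step 1 | trimethyl(pentadec-1-en-2-yloxy)silane | CCCCCCCCCCCCCC(=C)O[Si](C)(C)C
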